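Readings and results stem from a simulated flask with constants of no real substance; noise was put on by code.

The ratio of isomer of the product A to target is what these questions turn on, and early in the elm flask it is small: 0% against 14% at 3.00 h. So I reckon only that correction.

| flask | starting material | catalyst | remark | time |
|---|---|---|---|---|
| elm | 2 M | 100 mM | the very flask that is asked about, followed so far |  |
| maple | 2 M | 200 mM | run made earlier |  |
| flask | 2.0 M | 100 mM |  | 2.5 d |

- elm (time / h: target / %, isomer of the product A / %): 2.00: 11, 0; 3.00: 14, 0; 4.00: 13, 1; 6.00: 18, 4; 10.0: 23, 5; 15.0: 20, 14; 25.0: 21, 26
- maple (time / d: target / %, isomer of the product A / %): 0.333: 25, 11; 0.625: 24, 18; 1.04: 18, 23; 1.25: 17, 25; 1.67: 16, 34; 2.00: 14, 34; 2.50: 12, 35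

(readings scatter by 2 percentage points)

* share of target in target plus isomer of the product A at 30 min
* share of target in target plus isomer of the product A at 2.5 d
* which of target and isomer of the product A there is more of at 2.5 d

- reactions considered so far: isomer of the product A + catalyst <-> isomer of the product B + catalyst; target <-> isomer of the product A; starting material + catalyst <-> target + catalyst

Between 10.0 h and 25.0 h the elm flask gains 21 percentage points of isomer of the product A, while target stands near 22.0%. That reads as 0.0636 h⁻¹, the handover rate, a first-order constant: the fraction of target passing to isomer of the product A per unit time. While target climbs in a straight line from nothing, the ratio is half the handover rate times the time. The step from target to isomer of the product A is written without catalyst, so I put no catalyst term in it. My share at 30 min is 98.4%.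

Late is harder. By 25.0 h elm already reads more isomer of the product A than target, and maple, with twice the catalyst, reads a share of 25.5% at 2.50 d.

The forecast gives 98.5% and 23%, with isomer of the product A ahead: “Isomer A shows a clear lag, so it comes from the target”.

The flask gives 98.5% and 22.4%, with 40.6% of isomer of the product A, more than the 11.7% of target. The two stand level at 19.4% after 0.841 d.

    isomer of the product A + catalyst ⇌ isomer of the product B + catalyst, rate k1*[catalyst]*[isomer of the product A] forward; the back reaction follows from the equilibrium constant (K = 19.0, k = 0.00150 M⁻¹ min⁻¹)
    target ⇌ isomer of the product A (K = 21.0, k = 0.00100 min⁻¹)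
    starting material + catalyst ⇌ target + catalyst, rate k3*[starting material]*[catalyst] forward; the back reaction follows from the equilibrium constant (K = 0.420, k = 0.0110 M⁻¹ min⁻¹)

At 0.250 d, half the handover rate times the time is 19.1%, and the flask's ratio is 22.5%. The neighbour flask with 0.25 M of catalyst stands at 98.5% at 30 min, beside my 98.4%.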